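## Analysis of the target

The target is a 1,7,8,8a-tetrahydro-6H-isochromen-6-one. Ring A is the carbocycle C4a–C5–C6–C7–C8–C8a and ring B is the pyran O2–C1–C8a–C4a–C4–C3. A doubly vinylogous ester O2–C3=C4–C4a=C5(Cl)–C6=O runs through both rings and is extended by the E-alkene C1′=C2′ of the side chain.

Ring A carries three contiguous stereocentres: C7 (tertiary carbinol, methyl), C8 (secondary carbinol) and C8a (H). The C7 and C8 hydroxyls are cis, and C1 on C8a is cis to the C8 hydroxyl (7R,8R,8aS).

The side chain carries a second, remote group of three stereocentres: the tertiary carbinol C3′ (R) and a trans-2,3-disubstituted oxolane (C2″ S, C3″ S). Nothing relays stereochemistry between the two groups, so each needs its own absolute control.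

The sensitive functions are:
- the δ-hydroxy dienone, which can lose water by E1cB through the C8a–H;
- the α-ketol at C6/C7;
- the acid-labile dienol ether and the tertiary allylic alcohol;
- C8a, which can epimerize through the dienolate.

The structural feature that drives the plan is the oxidation pattern of ring A. C8 is a carbinol and C1 a methylene, so ring A with its six substituents (C4, Cl, O, CH3/OH, OH, C1) is a pentasubstituted phenol plus one oxygen atom at C7 and one molecule of water across C8=C8a. The hard part is to add these two elements to a flat ring with control of C7, C8 and C8a, without passing through the more highly oxidized azaphilone.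

## Retrosynthetic reasoning

**O2–C3 (ring B).** The enol ether bond of 21 is cut first, which leads to triol 20 and its silyl ether 19, a 3-alkynyl-2-chlorocyclohexenone with the C1 oxygen on the neighbouring carbon. In the forward sense the C1 alkoxide adds to C3, the δ-carbon of the dienynone. A 6-endo-dig closure is therefore the electronically favoured mode, and the acid-sensitive dienol ether appears only in the last step.

**C4–C4a (union of the two halves).** Cutting the sp–sp2 bond of 19 gives β-bromo enone 9 and terminal enyne 18. The bond is made by a Sonogashira coupling, for which a β-bromo enone is an ideal partner. The cut separates the two stereochemical groups, so each is made on a small fragment.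

**C7–O, C8–O and C8a–H (key disconnection).** Diol 9 is traced back to the flat phenol 6 by removing the oxygen at C6 of 9 (C7 of the target) and the elements of water from C5/C4 of 9 (C8/C8a of the target). The forward step must dearomatize 6 at the methyl-bearing ortho carbon with a chiral hypervalent iodine oxidant (dienone 7). It must then add a boron-tethered hydroxyl to the δ-carbon of the dienone from the face of the new tertiary hydroxyl (boronate 8), and the dienolate must be protonated at C4. This sets all three ring-A stereocentres in one operation from an achiral benzene ring. No redox corrections are needed afterwards, because 9 equals 6 plus O plus H2O.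

**Phenol 6.** The substituents of 6 are placed by ordinary arene chemistry from anisole 1: formylation para to the methoxy group (2), demethylation (3), chlorination at the only free position ortho to the hydroxyl (4), reduction (5) and silylation (6). The bromine of 1 is already at the future C4a.

**O1″–C2″ and C3′–O of enyne 18.** The oxolane and the tertiary carbinol are traced to the E-trisubstituted alkene of dienynol 15 through vinyl epoxide 16. Epoxidation followed by 5-exo opening by the primary hydroxyl is an anti addition across the E-alkene, which is exactly the C3′ (R)/C2″ (S) relationship. A syn-dihydroxylation of the same alkene would give the wrong diastereomer. The catalyst sets two stereocentres and the epoxide opening relays them.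

**Alkenes of 15.** The C6=C7 bond of 15 is cut to enal 13 and phosphonate 14 (Horner–Wadsworth–Emmons). The C2=C3 bond of 13 is cut to lactol 11 and ylide 12 (Wittig). Lactol 11 comes from lactone 10, whose single stereocentre becomes C3″ and is the only one bought.

## Alternatives that were turned down

**Alternative 1:** the textbook azaphilone route. The disconnection is O2–C3 and C7–O of an azaphilone. The forward key step is gold trichloride- or [Cu(MeCN)4]PF6/sparteine/O2-mediated cycloisomerization and oxidative dearomatization of the ortho-alkynyl resorcinol aldehyde A1 to the 6,8-dione A2, followed by reduction of C8=O and of C1=C8a. It was turned down for these reasons: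
- A2 is two oxidation levels above the target, at C8 and C1.
- The C8 carbonyl is the least electrophilic one (a vinylogous ester carbonyl). Hydride would rather attack C1 or the C6 dienone, and nucleophiles open the pyran of such systems at C1.
- C8 and C8a would have to be set late, by two reductions, on the fully elaborated and most sensitive compound, next to the side-chain alkene.
- It costs extra steps without removing the stereochemical problem.

**Alternative 2:** enzymatic arene cis-dihydroxylation. The disconnection is the C7–O and C8–O bonds of a cyclohexadiene cis-diol. The forward key step is microbial ipso,ortho-dihydroxylation of benzoic acid to A3, whose cis-diol has the C7/C8 oxygen pattern with a carboxyl where the C7 methyl must be. It was turned down because the carboxyl must be reduced to a methyl group over several steps. The bare diene of A3 also offers no handles for the regio- and stereocontrolled introduction of the C6 ketone, the C5 chlorine, the C4a alkyne and the C8a hydroxymethyl group. A3 is a fermentation product and not a catalogue compound.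

**Alternative 3:** annulation of ring A onto a preformed ring B. The disconnection is C8–C8a and C4a=C5. The forward key step is an aldol addition of the α′-enolate of dihydropyranone A4 to the chiral keto aldehyde A5, followed by an intramolecular aldol condensation of the chloromethyl ketone onto the C4a carbonyl. It was turned down for these reasons:
- A5 is an α-hydroxy-β-keto aldehyde prone to retro-Claisen cleavage and would itself need an enantioselective synthesis.
- The aldol must set C8 and C8a against C7 with only acyclic control.
- The ring closure asks a vinylogous ester carbonyl to act as the electrophile.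
- The α-chloro ketone enolate can also react by Darzens or Favorskii pathways.

Key step: step 6

## Assumptions

Assumption 1: (3S)-3-methyloxolan-2-one (10) is taken as a catalogue compound in enantiopure form.

Assumption 2: the sense of induction of the chiral iodane on phenol 6 cannot be derived from the structure alone. The atropisomer that gives (6R)-7 is meant and is written as (R), its antipode being equally accessible. The reagent is made beforehand from (R)-2,2′-diiodo-1,1′-binaphthalene and dimethyldioxirane.

## Route

Step 1
Reactants: 1 4-bromo-2-methoxy-1-methylbenzene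
Product: 2 2-bromo-4-methoxy-5-methylbenzaldehyde
Conditions: Cl2CHOMe, TiCl4, CH2Cl2, 0 °C; then H2O
Reagents that add atoms: dichloromethyl methyl ether, COC(Cl)Cl; water, O
Why: Rieche formylation; the methoxy group directs the electrophile to its para position, which is less crowded than the ortho position between OMe and Br, and aqueous work-up hydrolyses the α-chloro ether to the aldehyde.

Step 2
Reactants: 2 2-bromo-4-methoxy-5-methylbenzaldehyde
Product: 3 2-bromo-4-hydroxy-5-methylbenzaldehyde
Conditions: BBr3, CH2Cl2, −78 °C to rt; then H2O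
Reagents that add atoms: none
Why: Lewis-acid cleavage of the aryl methyl ether by BBr3; the aryl bromide and the aldehyde are inert to it.

Step 3
Reactants: 3 2-bromo-4-hydroxy-5-methylbenzaldehyde
Product: 4 2-bromo-3-chloro-4-hydroxy-5-methylbenzaldehyde
Conditions: NCS, TsOH·H2O (10 mol%), MeCN, rt
Reagents that add atoms: N-chlorosuccinimide, ClN1C(=O)CCC1=O
Why: Electrophilic aromatic chlorination; C3 is the only free position ortho to the hydroxyl and is also meta to the formyl group, so both directing effects agree.

Step 4
Reactants: 4 2-bromo-3-chloro-4-hydroxy-5-methylbenzaldehyde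
Product: 5 3-bromo-2-chloro-4-(hydroxymethyl)-6-methylphenol
Conditions: NaBH4, MeOH–THF, 0 °C
Reagents that add atoms: none
Why: Borohydride reduction of the aldehyde; this brings the future C1 to the alcohol level that the target needs, so no later reduction of ring B is required.

Step 5
Reactants: 5 3-bromo-2-chloro-4-(hydroxymethyl)-6-methylphenol
Product: 6 3-bromo-4-{[tert-butyl(dimethyl)silyl]oxymethyl}-2-chloro-6-methylphenol
Conditions: TBSCl (1.05 equiv), imidazole, DMF, 0 °C
Reagents that add atoms: tert-butyldimethylsilyl chloride, CC(C)(C)[Si](C)(C)Cl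
Why: Chemoselective silylation of the primary benzylic alcohol; the phenol is flanked by chlorine and methyl and should react much more slowly, and the ether keeps the benzylic alcohol from being oxidized in step 6.

Step 6
Reactants: 6 3-bromo-4-{[tert-butyl(dimethyl)silyl]oxymethyl}-2-chloro-6-methylphenol
Product: 9 (4S,5R,6R)-3-bromo-4-{[tert-butyl(dimethyl)silyl]oxymethyl}-2-chloro-5,6-dihydroxy-6-methylcyclohex-2-en-1-one, via ortho-quinol 7 (not isolated), via cyclic phenylboronate 8 (not isolated)
Conditions: (R)-2,2′-diiodyl-1,1′-binaphthalene (1.1 equiv), THF, −20 °C to rt; aq. NaHCO3 work-up; then PhB(OH)2 (1.5 equiv), iPr2NEt (20 mol%), 4 Å MS, PhMe, rt; then pinacol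
Reagents that add atoms: (R)-2,2′-diiodyl-1,1′-binaphthalene, O=I(=O)c1ccc2ccccc2c1-c1c(I(=O)=O)ccc2ccccc12; phenylboronic acid, OB(O)c1ccccc1
Why: Proposed new method: a boronic-acid hemiester 1,6-oxa-Michael addition onto an ortho-quinol, closest to two known reaction types, the boronic-acid-hemiester oxa-Michael addition to γ-hydroxy enones and the acetalization/oxa-Michael cascade of para-quinols with aldehydes. The first stage is a known hydroxylative phenol dearomatization: the phenol oxygen binds the pentavalent iodine centre and an iodyl oxygen is passed to the methyl-bearing ortho carbon in a [2,3]-type shift, which gives dienone 7 and sets C6 (C7 of the target) under control of the chiral biaryl backbone. The step needs the oxygen at the C–CH3 and not at the C–Cl ortho carbon; the alkyl-bearing carbon is the more electron-rich one, and oxygenation at the other would end in an ortho-quinone after loss of HCl. In the second stage the tertiary hydroxyl condenses with PhB(OH)2 and the amine turns the B–OH into a boronate nucleophile that can reach only C5 (C8 of the target), the δ-terminus of the chloro-bromo-dienone, through a 5-exo-trig closure of the transient dioxaborolane ring, the only ring this step closes; this fixes the C5 oxygen cis to the C6 oxygen. The dienolate is then protonated at C4 (C8a of the target) from the face opposite the newly fused boronate ring. The same epimer should also be the thermodynamic one, because it alone lets the C4 side chain sit pseudo-axial, free of A(1,2) strain with the C3 bromine, while the C5 hydroxyl and the C6 methyl stay equatorial; the amine can equilibrate C4 through the dienolate. The intramolecular addition has to outrun [4+2] dimerization of 7, which the three substituents on the diene (Cl, Br, silyloxymethyl) should slow; transesterification with pinacol then frees diol 9.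

Step 7
Reactants: 10 (3S)-3-methyloxolan-2-one
Product: 11 (3S)-3-methyloxolan-2-ol (mixture of anomers)
Conditions: iBu2AlH (1.1 equiv), CH2Cl2, −78 °C; aq. potassium sodium tartrate
Reagents that add atoms: none
Why: Partial reduction of the lactone to the lactol, a masked 4-hydroxy-2-methylbutanal; at −78 °C the tetrahedral aluminate does not collapse, so over-reduction and epimerization of the α-stereocentre are avoided.

Step 8
Reactants: 11 (3S)-3-methyloxolan-2-ol; 12 2-(triphenyl-λ5-phosphanylidene)propanal
Product: 13 (2E,4S)-6-hydroxy-2,4-dimethylhex-2-enal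
Conditions: PhMe, 90 °C
Reagents that add atoms: none
Why: Wittig reaction of the open hydroxy aldehyde form of the lactol with a stabilized ylide, which gives the E-trisubstituted enal; the α-methyl group of the product slows both a second olefination and 5-exo oxa-Michael closure of the free hydroxyl.

Step 9
Reactants: 13 (2E,4S)-6-hydroxy-2,4-dimethylhex-2-enal; 14 diethyl [3-(trimethylsilyl)prop-2-yn-1-yl]phosphonate
Product: 15 (3S,4E,6E)-3,5-dimethyl-9-(trimethylsilyl)nona-4,6-dien-8-yn-1-ol
Conditions: 14, LiN(SiMe3)2, THF, −78 °C; then 13, −78 to 0 °C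
Reagents that add atoms: none
Why: Horner–Wadsworth–Emmons olefination with a propargylic phosphonate anion, which gives the E-enyne; the anion is less basic than an alkoxide, so the free hydroxyl is tolerated.

Step 10
Reactants: 15 (3S,4E,6E)-3,5-dimethyl-9-(trimethylsilyl)nona-4,6-dien-8-yn-1-ol
Product: 18 (2R,3E)-2-[(2S,3S)-3-methyloxolan-2-yl]hex-3-en-5-yn-2-ol, via vinyl epoxide 16 (not isolated), via C-silylated oxolane carbinol 17 (not isolated)
Conditions: 1,2:4,5-di-O-isopropylidene-β-D-erythro-2,3-hexodiulo-2,6-pyranose (30 mol%), KHSO5, K2CO3, Bu4NHSO4, MeCN–CH2(OMe)2–aq. buffer (pH 10.5), 0 °C; then K2CO3, MeOH, 40 °C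
Reagents that add atoms: potassium peroxymonosulfate, OOS(=O)(=O)[O-].[K+]
Why: Shi epoxidation by the chiral dioxirane at the electron-richer trisubstituted C4=C5 alkene; the D-fructose-derived ketone gives (R,R)-epoxides from E-trisubstituted alkenes by reagent control. Under base the primary alkoxide opens the epoxide at the secondary carbon (5-exo-tet, SN2, inversion), which sets the oxolane C2 (S) and leaves the tertiary carbinol (R) untouched. The same methanolic carbonate removes the alkynyl silyl group.

Step 11
Reactants: 9 (4S,5R,6R)-3-bromo-4-{[tert-butyl(dimethyl)silyl]oxymethyl}-2-chloro-5,6-dihydroxy-6-methylcyclohex-2-en-1-one; 18 (2R,3E)-2-[(2S,3S)-3-methyloxolan-2-yl]hex-3-en-5-yn-2-ol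
Product: 19 (4S,5R,6R)-4-{[tert-butyl(dimethyl)silyl]oxymethyl}-2-chloro-5,6-dihydroxy-3-{(3E,5R)-5-hydroxy-5-[(2S,3S)-3-methyloxolan-2-yl]hex-3-en-1-yn-1-yl}-6-methylcyclohex-2-en-1-one
Conditions: Pd(PPh3)2Cl2 (5 mol%), CuI (10 mol%), Et3N, THF, rt
Reagents that add atoms: none
Why: Sonogashira coupling; oxidative addition of zerovalent palladium into the β-bromo enone is fast at room temperature while the α-chlorine stays untouched, and a tertiary amine base avoids addition–elimination at the β-carbon.

Step 12
Reactants: 19 (4S,5R,6R)-4-{[tert-butyl(dimethyl)silyl]oxymethyl}-2-chloro-5,6-dihydroxy-3-{(3E,5R)-5-hydroxy-5-[(2S,3S)-3-methyloxolan-2-yl]hex-3-en-1-yn-1-yl}-6-methylcyclohex-2-en-1-one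
Product: 21 (7R,8R,8aS)-5-chloro-7,8-dihydroxy-3-{(1E,3R)-3-hydroxy-3-[(2S,3S)-3-methyloxolan-2-yl]but-1-en-1-yl}-7-methyl-1,7,8,8a-tetrahydro-6H-isochromen-6-one, via desilylated triol 20 (not isolated)
Conditions: Bu4NF (1.1 equiv), THF, 0 °C; pH 7 buffer
Reagents that add atoms: none
Why: Fluoride cleaves the silyl ether and the C1 alkoxide adds to C3, the δ-carbon of the dienynone (6-endo-dig oxa-conjugate addition); attack at C4 (5-exo) has no carbonyl stabilization. The C8 hydroxyl could reach C3 only through a bridged ring with a bridgehead alkene, so ring B should close selectively.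

## Compound list

1 | 4-bromo-2-methoxy-1-methylbenzene | COc1cc(Br)ccc1C | starting material
2 | 2-bromo-4-methoxy-5-methylbenzaldehyde | COc1cc(Br)c(C=O)cc1C | intermediate
3 | 2-bromo-4-hydroxy-5-methylbenzaldehyde | Oc1cc(Br)c(C=O)cc1C | intermediate
4 | 2-bromo-3-chloro-4-hydroxy-5-methylbenzaldehyde | Oc1c(Cl)c(Br)c(C=O)cc1C | intermediate
5 | 3-bromo-2-chloro-4-(hydroxymethyl)-6-methylphenol | Oc1c(Cl)c(Br)c(CO)cc1C | intermediate
6 | 3-bromo-4-{[tert-butyl(dimethyl)silyl]oxymethyl}-2-chloro-6-methylphenol | Oc1c(Cl)c(Br)c(CO[Si](C)(C)C(C)(C)C)cc1C | intermediate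
7 | (6R)-3-bromo-4-{[tert-butyl(dimethyl)silyl]oxymethyl}-2-chloro-6-hydroxy-6-methylcyclohexa-2,4-dien-1-one | O=C1C(Cl)=C(Br)C(CO[Si](C)(C)C(C)(C)C)=C[C@@]1(C)O | intermediate
8 | (3aR,4S,7aR)-5-bromo-4-{[tert-butyl(dimethyl)silyl]oxymethyl}-6-chloro-7a-methyl-2-phenyl-3a,4-dihydro-1,3,2-benzodioxaborol-7(7aH)-one (cyclic phenylboronate of 9) | BrC1=C(Cl)C(=O)[C@]2(C)OB(c3ccccc3)O[C@@H]2[C@@H]1CO[Si](C)(C)C(C)(C)C | intermediate
9 | (4S,5R,6R)-3-bromo-4-{[tert-butyl(dimethyl)silyl]oxymethyl}-2-chloro-5,6-dihydroxy-6-methylcyclohex-2-en-1-one | BrC1=C(Cl)C(=O)[C@](C)(O)[C@H](O)[C@@H]1CO[Si](C)(C)C(C)(C)C | intermediate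
10 | (3S)-3-methyloxolan-2-one | C[C@H]1CCOC1=O | starting material
11 | (3S)-3-methyloxolan-2-ol (anomer mixture) | C[C@H]1CCOC1O | intermediate
12 | 2-(triphenyl-λ5-phosphanylidene)propanal | CC(C=O)=P(c1ccccc1)(c1ccccc1)c1ccccc1 | starting material
13 | (2E,4S)-6-hydroxy-2,4-dimethylhex-2-enal | C[C@H](/C=C(\C)C=O)CCO | intermediate
14 | diethyl [3-(trimethylsilyl)prop-2-yn-1-yl]phosphonate | CCOP(=O)(CC#C[Si](C)(C)C)OCC | starting material
15 | (3S,4E,6E)-3,5-dimethyl-9-(trimethylsilyl)nona-4,6-dien-8-yn-1-ol | C[C@H](/C=C(\C)/C=C/C#C[Si](C)(C)C)CCO | intermediate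
16 | (3S)-3-{(2R,3R)-3-methyl-3-[(1E)-4-(trimethylsilyl)but-1-en-3-yn-1-yl]oxiran-2-yl}butan-1-ol | C[C@H]([C@H]1O[C@]1(C)/C=C/C#C[Si](C)(C)C)CCO | intermediate
17 | (2R,3E)-2-[(2S,3S)-3-methyloxolan-2-yl]-6-(trimethylsilyl)hex-3-en-5-yn-2-ol | C[C@H]1CCO[C@@H]1[C@](C)(O)/C=C/C#C[Si](C)(C)C | intermediate
18 | (2R,3E)-2-[(2S,3S)-3-methyloxolan-2-yl]hex-3-en-5-yn-2-ol | C[C@H]1CCO[C@@H]1[C@](C)(O)/C=C/C#C | intermediate
19 | (4S,5R,6R)-4-{[tert-butyl(dimethyl)silyl]oxymethyl}-2-chloro-5,6-dihydroxy-3-{(3E,5R)-5-hydroxy-5-[(2S,3S)-3-methyloxolan-2-yl]hex-3-en-1-yn-1-yl}-6-methylcyclohex-2-en-1-one | C[C@H]1CCO[C@@H]1[C@](C)(O)/C=C/C#CC1=C(Cl)C(=O)[C@](C)(O)[C@H](O)[C@@H]1CO[Si](C)(C)C(C)(C)C | intermediate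
20 | (4S,5R,6R)-2-chloro-5,6-dihydroxy-4-(hydroxymethyl)-3-{(3E,5R)-5-hydroxy-5-[(2S,3S)-3-methyloxolan-2-yl]hex-3-en-1-yn-1-yl}-6-methylcyclohex-2-en-1-one | C[C@H]1CCO[C@@H]1[C@](C)(O)/C=C/C#CC1=C(Cl)C(=O)[C@](C)(O)[C@H](O)[C@@H]1CO | intermediate
21 | (7R,8R,8aS)-5-chloro-7,8-dihydroxy-3-{(1E,3R)-3-hydroxy-3-[(2S,3S)-3-methyloxolan-2-yl]but-1-en-1-yl}-7-methyl-1,7,8,8a-tetrahydro-6H-isochromen-6-one | C[C@H]1CCO[C@@H]1[C@](C)(O)/C=C/C1=CC2=C(Cl)C(=O)[C@](C)(O)[C@H](O)[C@@H]2CO1 | target

## Step count and least certain steps

Total step count: 12. Longest linear sequence: 8 steps (steps 1 to 6, then 11 and 12).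

**Step 6 (key step, bears the label).** Most likely failure: the hemiboronate of the hindered, hydrogen-bonded tertiary hydroxyl of 7 forms or cyclizes too slowly, so that the dienone is consumed by [4+2] dimerization before the 1,6-addition. Insufficient enantioselection in the oxygen transfer is the second concern. The fallback uses known chemistry and sets out from 6. The same dearomatization is followed in the flask by hydroxyl-directed epoxidation of the C4=C5 bond of 7 (mCPBA, or VO(acac)2/tBuOOH). This gives the syn-epoxy quinol (1S,2R,6S)-5-bromo-6-{[tert-butyl(dimethyl)silyl]oxymethyl}-4-chloro-2-hydroxy-2-methyl-7-oxabicyclo[4.1.0]hept-4-en-3-one F1, in which the epoxide blocks dimerization and holds the C5 oxygen cis to the C6 hydroxyl. SmI2 (2 equiv, THF–MeOH, −78 °C) then cleaves the C–O bond of this γ,δ-epoxy enone at the γ-carbon, and protonation of the samarium dienolate at C4 returns to the route at 9.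

**Step 10.** Most likely failure: the vinyl epoxide 16 opens at its tertiary allylic carbon (6-endo, giving an oxane) or is solvolysed, because that carbon is activated by the enyne. The fallback sets out from 13 and removes the vinyl group from the epoxide:
- Luche reduction (NaBH4, CeCl3·7H2O, MeOH) gives (2E,4S)-2,4-dimethylhex-2-ene-1,6-diol F2.
- Sharpless asymmetric epoxidation (Ti(OiPr)4, D-(−)-diethyl tartrate, tBuOOH, 4 Å MS, CH2Cl2, −20 °C) gives [(2R,3R)-3-[(2S)-4-hydroxybutan-2-yl]-2-methyloxiran-2-yl]methanol F3.
- The tertiary epoxide carbon of F3 is deactivated by the hydroxymethyl group, so titanium-assisted 5-exo opening at C3 gives (2R)-2-[(2S,3S)-3-methyloxolan-2-yl]propane-1,2-diol F4.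
- Parikh–Doering oxidation gives (2S)-2-hydroxy-2-[(2S,3S)-3-methyloxolan-2-yl]propanal F5.
- Horner–Wadsworth–Emmons reaction with 14 comes back to the route at 17, which K2CO3/MeOH converts to 18 as in step 10.

**Step 12.** Most likely failure: in the basic fluoride medium, loss of water across C8–C8a (E1cB through the C8a–H, vinylogous to the ketone) or retro-aldol cleavage of C7–C8 competes with ring closure. The fallback sets out from 19 and replaces the anionic closure by π-acid activation. HF·pyridine (buffered with pyridine, THF, 0 °C) removes the silyl group without base, and triol 20 is isolated. Ph3PAuNTf2 (monovalent gold, 2 mol%, CH2Cl2, rt) then activates the alkyne for 6-endo-dig attack of the primary hydroxyl at C3 and returns to 21. This fallback makes no compound outside the list (F0).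

**Step 5.** Most likely failure: the phenol is silylated as well, because phenoxides are good silyl acceptors even when hindered, and a mixture of ethers results. The fallback sets out from 5. Exhaustive silylation (TBSCl 2.5 equiv, imidazole, DMF, rt) gives tert-butyl{[2-bromo-4-{[tert-butyl(dimethyl)silyl]oxy}-3-chloro-5-methylphenyl]methoxy}dimethylsilane F6. K2CO3 in MeOH at 0 °C then cleaves only the aryl silyl ether and returns to 6.

## Further compounds

F1 | step 6 | (1S,2R,6S)-5-bromo-6-{[tert-butyl(dimethyl)silyl]oxymethyl}-4-chloro-2-hydroxy-2-methyl-7-oxabicyclo[4.1.0]hept-4-en-3-one | O=C1C(Cl)=C(Br)[C@@]2(CO[Si](C)(C)C(C)(C)C)O[C@H]2[C@@]1(C)O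
F2 | step 10 | (2E,4S)-2,4-dimethylhex-2-ene-1,6-diol | C[C@H](/C=C(\C)CO)CCO
F3 | step 10 | [(2R,3R)-3-[(2S)-4-hydroxybutan-2-yl]-2-methyloxiran-2-yl]methanol | C[C@H]([C@H]1O[C@]1(C)CO)CCO
F4 | step 10 | (2R)-2-[(2S,3S)-3-methyloxolan-2-yl]propane-1,2-diol | C[C@H]1CCO[C@@H]1[C@](C)(O)CO
F5 | step 10 | (2S)-2-hydroxy-2-[(2S,3S)-3-methyloxolan-2-yl]propanal | C[C@H]1CCO[C@@H]1[C@](C)(O)C=O
F0 | step 12 | none | none
F6 | step 5 | tert-butyl{[2-bromo-4-{[tert-butyl(dimethyl)silyl]oxy}-3-chloro-5-methylphenyl]methoxy}dimethylsilane | CC(C)(C)[Si](C)(C)OCc1cc(C)c(O[Si](C)(C)C(C)(C)C)c(Cl)c1Br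
A1 | alternative 1 | 3-chloro-4,6-dihydroxy-2-{(3E,5R)-5-hydroxy-5-[(2S,3S)-3-methyloxolan-2-yl]hex-3-en-1-yn-1-yl}-5-methylbenzaldehyde | C[C@H]1CCO[C@@H]1[C@](C)(O)/C=C/C#Cc1c(Cl)c(O)c(C)c(O)c1C=O
A2 | alternative 1 | (7R)-5-chloro-7-hydroxy-3-{(1E,3R)-3-hydroxy-3-[(2S,3S)-3-methyloxolan-2-yl]but-1-en-1-yl}-7-methyl-6H-isochromene-6,8(7H)-dione | C[C@H]1CCO[C@@H]1[C@](C)(O)/C=C/C1=CC2=C(Cl)C(=O)[C@](C)(O)C(=O)C2=CO1
A3 | alternative 2 | (1S,2R)-1,2-dihydroxycyclohexa-3,5-diene-1-carboxylic acid | OC(=O)[C@]1(O)C=CC=C[C@H]1O
A4 | alternative 3 | 6-{(1E,3R)-3-hydroxy-3-[(2S,3S)-3-methyloxolan-2-yl]but-1-en-1-yl}-2,3-dihydro-4H-pyran-4-one | C[C@H]1CCO[C@@H]1[C@](C)(O)/C=C/C1=CC(=O)CCO1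
A5 | alternative 3 | (2R)-4-chloro-2-hydroxy-2-methyl-3-oxobutanal | O=C[C@@](C)(O)C(=O)CCl
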